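The readings stem from a simulated flask for an exercise; scatter was added.

all flasks: L 0.10 M

| run | Z | E | remark | time |
|---|---|---|---|---|
| teal | 0.010 M | 4.9 × 10⁻⁴ mol% | run made earlier |  |
| green | 0.010 M | 0.0011 mol% | run made earlier |  |
| dawn | 0.0100 M | 7.5 × 10⁻⁴ mol% |  | 25 h |
| noon | 0.0100 M | 0.0015 mol% |  | 25 h |

- teal (time / h: G / %, L / %): 1.50: 9.1, 80.8; 4.00: 25.9, 52.6; 8.00: 59.4, 8.7; 12.0: 59.9, 0.7; 20.0: 51.1, 0.3
- green (time / h: G / %, L / %): 1.50: 20.4, 69.0; 4.00: 69.9, 11.1; 8.00: 69.5, 0.3; 12.0: 63.2, 0.2; 20.0: 56.0, 0.1

(readings scatter by 0.3 percentage points)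

- which of the two there is more of at the end, dawn (Q / G)
- which of the two there is more of at the end, noon (Q / G)
- how much G is there at the end, in percent of the L charged: dawn
- how much G is there at the end, in percent of the L charged: noon

- G peaks and then falls. In green, with L at 0.3% by 8.00 h, G falls 1.75 times faster per hour between the first two late readings than between the last two, and those stretches have midpoints 6.00 h apart.
- So you can read the relaxation half-life, the time in which the rate of G's fall drops by a factor of 2 once L is nearly used,: 7.43 h.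
- Count that half-life forward: the fall from 20.0 h to 25 h is 0.336 of the fall from 12.0 h to 20.0 h.
- Applied to each run, and assuming teal shares the half-life, this puts G at 25 h at 53.6% for green and 48.1% for teal.
- A straight line in loading then gives 50.5% for dawn and 57.1% for noon, but noon lies beyond green, so this is the weak link.
- Reforge it: teal has 8.7% of L at 8.00 h and green 11.1% at 4.00 h, with loadings 2.24 times apart, so the clock of L runs with the loading and the line belongs in its inverse.
- My numbers become 51.5% for dawn and 54.7% for noon. Dawn's G exceeds the 48.5% it leaves of the charge, so G leads Q there, and in noon too.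
- The forecast, reckoned otherwise, says G and G, with 50.3% and 54.3%, dawn being “nearly tied with Q and only marginally G”.
- The flask gives G and G: dawn G 51.5%, Q 30.3%; noon G 55.1%, Q 33.3%.

    L + Z → D (k = 9.80 × 10⁻⁴ M⁻¹ s⁻¹)
    G ⇌ Q (K = 0.680, k = 1.30 × 10⁻⁵ s⁻¹)
    L + E → G + E, rate k3*[L]*[E]/(1 + ([L]/Km3) + ([L]/Ksi3)^2) (0.150 M, 25.0 mM, k = 550 M⁻¹ s⁻¹)
    2 L → X (k = 7.70 × 10⁻⁵ M⁻¹ s⁻¹)

- At 3.62 h in dawn, G is made 9.49 times faster than it is used up, each step taken net, and L is under 2% of its charge by 6.73 h. Counted in the half-life you read, which carries the scatter of the readings, the remaining 18.3 h are an estimated 2.46 half-lives, and dawn stands at 51.5% against 48.7% at ten times the time.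
- In the neighbour of dawn charged with 0.040 M of Z, the same count says Q over G should stand near dawn's 0.588. The neighbour gives G 43.2% and Q 25.7%, a ratio of 0.595.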